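Start with what stops the flask.

all flasks: starting material 0.10 M; reagent 4.00 equiv; free catalyst 0.52 mol%; time 8.0 min

|  | remark | temperature |
|---|---|---|
| beta | at 80 °C until 1.5 min, from then on at 65 °C |  |
| epsilon |  | 80 °C |
| eta |  | 65 °C |

    starting material + reagent + free catalyst ⇌ product + free catalyst, rate k1*[starting material]*[reagent]*[free catalyst] forward; the back reaction follows from the equilibrium constant (K1 = 0.86 M⁻¹, k1 = 110 M⁻² s⁻¹, Ea1 = 36.0 kJ mol⁻¹, ΔH1 = −22.0 kJ mol⁻¹)
    starting material + free catalyst → spent catalyst (k2 = 0.38 M⁻¹ s⁻¹, Ea2 = 63.0 kJ mol⁻¹)
    (constants at 80 °C)

- the constants hold at 80 °C; other temperatures follow from the activation energies and enthalpies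

* which flask leads in amount of product, in percent of the starting material charged ("all alike" within 1.5 percentage points) (beta / epsilon / eta / all alike)
* how much product is there at the end, in percent of the starting material charged: beta
* how much product is there at the end, in percent of the starting material charged: epsilon
* how much product is there at the end, in percent of the starting material charged: eta

Step 1 is catalysed, so the free catalyst speeds the approach to its balance without shifting that balance, while step 2 removes the free catalyst. My reckoning begins at that balance. Solving K = [product]/([starting material][reagent]) as a quadratic with the charges gives, at 80 °C:

ceiling = 24.4%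

Call this the ceiling, the yield of product at the balance of step 1.

Now take the given numbers in turn. K1 has to be known best: at twice its value the ceiling reads 38.3%. The zero of the scale is an enthalpy of nil, with one ceiling for every temperature. The real −22.0 kJ mol⁻¹ lifts K to 1.20 M⁻¹ at 65 °C, so:

ceiling at 65 °C = 30.7%

The rate constants rank second, and they enter through the reach, the pseudo-first-order rate of relaxation of step 1 over the rate at which the free catalyst is lost, both taken at the start:

reach at 80 °C = 2.50
reach at 65 °C = 3.02

The part of the ceiling missed is about exp(−reach). Halving the reach at 80 °C raises that part to 28.6%. The activation energies act through the ratio of 2.6 to 1.7. So I commit to 22.4% for epsilon and 29.2% for eta. For beta, the loss of free catalyst slows as [starting material] falls, so I reckon it with the [starting material] that the ceiling leaves; this puts the free catalyst at 7.54% at the change of temperature, an estimate on the high side, since [starting material] begins above that level. That leaves a reach of about 0.228 at 65 °C, so beta should stay close to epsilon.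

The forecast gives 24.5% for beta, 23.1% for epsilon and 29.9% for eta, “leaving eta clearly ahead”. Its figures for epsilon and eta lie above mine.

The simulation gives 24.4% for beta, 23.0% for epsilon and 29.8% for eta, so eta leads.

Eta ends below its ceiling of 30.7%, and epsilon ends below its ceiling of 24.4%, which is close to thermodynamic control. The falling back of product is the main reason eta stops there: with that back reaction struck out, eta ends at 76.0%. For a neighbour of epsilon charged with 16.0 equiv of reagent, the ceiling reads 57.0%, and that flask ends at 56.8%.

The numbers of this flask were set for the occasion; the result is computed.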